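**Plan**

1. Ring numbering: C1 (OMe), C2 (OH), C3 (OBz), C4 (OH), C5 (alkene carbon carrying C6H2OBz), C5a (alkene CH). The enabling feature is that the C1 and C4 oxygens are para on the six-membered carbocycle (a masked hydroquinone), and that the trans C2–OH/C3–OBz pair is what an oxirane across C2–C3 leaves when benzoate opens it at C3.
2. The retrosynthesis cuts, in order: the C6–O benzoate, the C4 carbinol C–H (back to a C4 enone), the C3–OBz bond (back to the C2/C3 oxirane), the C4 ketone (back to a dimethyl ketal), the C1 O–Me and C1–H bonds (back to a C1 ketone), and both oxirane C–O bonds. This leads to quinone monoketal 4 and, by rearomatisation, to phenol 2 and aldehyde 1.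
3. Forward, the carbocycle is the benzene ring of 1 and no C–C bond is made. The only ring formed is the oxirane (step 3), and it is opened again in step 8.
4. Stereochemistry: C2 and C3 are set in absolute terms by the tartrate-controlled epoxidation. C1 follows from hydride delivery directed by the oxirane oxygen (anti), C3 is inverted by the SN2 opening with benzoate, and C4 follows from axial hydride addition in the Luche reduction.

Key step: step 3

Assumption: D-(−)-diisopropyl tartrate is taken to be the enantiomer that leads to the (1S,6R) oxirane 7; the sense of induction is to be checked on the first batch, and L-(+)-diisopropyl tartrate replaces it with no other change if the mirror-image oxirane forms.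

**Route**

Step 1
Reactants: 1 5-hydroxy-2-methoxybenzaldehyde
Product: 2 3-(hydroxymethyl)-4-methoxyphenol
Conditions: NaBH4, EtOH, 0 °C to rt
Reagents that add atoms: none
Why: Borohydride reduction of an aryl aldehyde to the benzylic alcohol, to which the phenol and the aryl methyl ether are inert.

Step 2
Reactants: 2 3-(hydroxymethyl)-4-methoxyphenol; 3 methanol
Product: 4 3-(hydroxymethyl)-4,4-dimethoxycyclohexa-2,5-dien-1-one
Conditions: PhI(OAc)2 (1.1 equiv), MeOH, 0 °C; solid NaHCO3 quench
Reagents that add atoms: methanol, CO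
Why: Oxidative dearomatisation of a para-methoxyphenol by a hypervalent iodine diacetate, in which methanol traps the oxidised ring at the methoxy-bearing carbon and so gives the para-quinone monoketal with the ketone at the former phenol carbon (C1) and the ketal at C4, without creating a stereocentre.

Step 3
Reactants: 4 3-(hydroxymethyl)-4,4-dimethoxycyclohexa-2,5-dien-1-one; 5 trityl hydroperoxide
Product: 7 (1S,6R)-4-(hydroxymethyl)-5,5-dimethoxy-7-oxabicyclo[4.1.0]hept-3-en-2-one, via sodium β-peroxy enolate 6 (not isolated)
Conditions: Ph3COOH (1.5 equiv), NaN(SiMe3)2 (2.5 equiv), D-(−)-diisopropyl tartrate (1.2 equiv), toluene, −78 to −50 °C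
Reagents that add atoms: trityl hydroperoxide, OOC(c1ccccc1)(c1ccccc1)c1ccccc1
Why: Weitz–Scheffer nucleophilic epoxidation: sodium trityl peroxide adds in conjugate fashion to C3, the β-carbon of the unsubstituted enone alkene, to give dienolate 6, whose α-carbon C2 then attacks the peroxide oxygen bound to C3 and expels trityl oxide, so that the C3–O and C2–O bonds form one after the other. The closest known reaction type is the tartrate-mediated asymmetric nucleophilic epoxidation of hydroxymethyl-bearing quinone monoketals with trityl hydroperoxide and a sodium amide base. The oxirane closes by a 3-exo-tet displacement at oxygen and is therefore cis-fused to the carbocycle. C3 and C2 are set together by the face on which the peroxide is delivered, and that face is chosen by the chiral sodium tartrate aggregate, which holds the C6 alkoxide of 4 and the peroxide anion in one complex. The step needs site selectivity between two enone alkenes and enantiofacial selectivity: the first is secured by the substrate, because the competing alkene ends in the fully substituted β-carbon C5, and the second by the tartrate, while the C4 ketal keeps C1 and C4 at different oxidation levels for later use.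

Step 4
Reactants: 7 (1S,6R)-4-(hydroxymethyl)-5,5-dimethoxy-7-oxabicyclo[4.1.0]hept-3-en-2-one; 8 tert-butyldimethylsilyl chloride
Product: 9 (1S,6R)-4-[(tert-butyldimethylsilyloxy)methyl]-5,5-dimethoxy-7-oxabicyclo[4.1.0]hept-3-en-2-one
Conditions: TBSCl, imidazole, CH2Cl2, 0 °C
Reagents that add atoms: tert-butyldimethylsilyl chloride, CC(C)(C)[Si](C)(C)Cl
Why: Silylation of the only hydroxyl group, a primary alcohol, with a silyl chloride and imidazole, placed after the epoxidation because that step needs the free alcohol as its anchor.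

Step 5
Reactants: 9 (1S,6R)-4-[(tert-butyldimethylsilyloxy)methyl]-5,5-dimethoxy-7-oxabicyclo[4.1.0]hept-3-en-2-one
Product: 10 (1R,2S,6R)-4-[(tert-butyldimethylsilyloxy)methyl]-5,5-dimethoxy-7-oxabicyclo[4.1.0]hept-3-en-2-ol (C1 hydroxyl trans to the oxirane oxygen)
Conditions: i-Bu2AlH (1.3 equiv), THF, −78 °C
Reagents that add atoms: none
Why: 1,2-Reduction of the enone carbonyl by i-Bu2AlH, in which aluminium bound to the oxirane oxygen should deliver hydride to the oxirane face of C1 and so place the new hydroxyl trans to the oxirane (anti epoxy alcohol), the known behaviour of this reductant with epoxy quinone monoketals.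

Step 6
Reactants: 10 (1R,2S,6R)-4-[(tert-butyldimethylsilyloxy)methyl]-5,5-dimethoxy-7-oxabicyclo[4.1.0]hept-3-en-2-ol; 11 iodomethane
Product: 12 (1R,2S,6R)-4-[(tert-butyldimethylsilyloxy)methyl]-2,5,5-trimethoxy-7-oxabicyclo[4.1.0]hept-3-ene (numbered as in 10)
Conditions: MeI (5 equiv), then NaH, THF/DMF, 0 °C
Reagents that add atoms: iodomethane, CI
Why: Williamson ether synthesis on the C1 alkoxide with iodomethane present from the start so that O-methylation outruns Payne rearrangement, the C1 configuration being kept because only the O–H bond reacts.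

Step 7
Reactants: 12 (1R,2S,6R)-4-[(tert-butyldimethylsilyloxy)methyl]-2,5,5-trimethoxy-7-oxabicyclo[4.1.0]hept-3-ene; 13 water
Product: 14 (1R,5S,6R)-3-[(tert-butyldimethylsilyloxy)methyl]-5-methoxy-7-oxabicyclo[4.1.0]hept-3-en-2-one (C4 ketone, C2/C3 oxirane, C1 methoxy)
Conditions: pyridinium p-toluenesulfonate (0.2 equiv), acetone/H2O (10:1), 25–40 °C
Reagents that add atoms: water, O
Why: Mild acid-catalysed hydrolysis of the dimethyl ketal through an allylic oxocarbenium ion gives the conjugated enone, and the primary silyl ether, the methyl ether and the electron-poor oxirane should tolerate the pyridinium salt.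

Step 8
Reactants: 14 (1R,5S,6R)-3-[(tert-butyldimethylsilyloxy)methyl]-5-methoxy-7-oxabicyclo[4.1.0]hept-3-en-2-one; 15 benzoic acid
Product: 16 (1S,5S,6R)-3-[(tert-butyldimethylsilyloxy)methyl]-6-hydroxy-5-methoxy-2-oxocyclohex-3-en-1-yl benzoate
Conditions: PhCO2H (3 equiv), PhCO2Cs (0.3 equiv), DMF, 0 °C to rt; crude product taken on at once
Reagents that add atoms: benzoic acid, OC(=O)c1ccccc1
Why: SN2 opening of an α,β-epoxy ketone by a carboxylate at the carbon α to the carbonyl (C3), which the adjacent C=O activates, proceeds with inversion so that the benzoate enters trans to the C2 oxygen, while the excess benzoic acid protonates the aldolate at once and holds back retro-aldol cleavage and β-elimination.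

Step 9
Reactants: 16 (1S,5S,6R)-3-[(tert-butyldimethylsilyloxy)methyl]-6-hydroxy-5-methoxy-2-oxocyclohex-3-en-1-yl benzoate
Product: 17 (1R,2S,5S,6R)-3-[(tert-butyldimethylsilyloxy)methyl]-2,6-dihydroxy-5-methoxycyclohex-3-en-1-yl benzoate
Conditions: NaBH4, CeCl3·7H2O, MeOH, −78 °C; AcOH quench at −78 °C
Reagents that add atoms: none
Why: Luche 1,2-reduction, in which hydride should add axially to C4 of the all-equatorial half-chair of 16 from the face opposite the axial C3–H and so give the pseudo-equatorial C4 hydroxyl trans to the C3 benzoate.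

Step 10
Reactants: 17 (1R,2S,5S,6R)-3-[(tert-butyldimethylsilyloxy)methyl]-2,6-dihydroxy-5-methoxycyclohex-3-en-1-yl benzoate
Product: 18 (1R,2S,5S,6R)-2,6-dihydroxy-3-(hydroxymethyl)-5-methoxycyclohex-3-en-1-yl benzoate
Conditions: HF·pyridine, pyridine/THF, 0 °C
Reagents that add atoms: none
Why: Fluoride-mediated desilylation under buffered, weakly acidic conditions removes the primary silyl ether without the basic medium that would let the C3 benzoate migrate to a neighbouring hydroxyl.

Step 11
Reactants: 18 (1R,2S,5S,6R)-2,6-dihydroxy-3-(hydroxymethyl)-5-methoxycyclohex-3-en-1-yl benzoate; 19 benzoyl chloride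
Product: 20 [(3S,4R,5R,6S)-5-(benzoyloxy)-4,6-dihydroxy-3-methoxycyclohex-1-en-1-yl]methyl benzoate (CNP0349013.8)
Conditions: BzCl (1.05 equiv), 2,4,6-collidine, CH2Cl2, −78 to −40 °C
Reagents that add atoms: benzoyl chloride, O=C(Cl)c1ccccc1
Why: Kinetically selective acylation of the primary allylic alcohol over the two flanked secondary alcohols with a slight excess of acid chloride and a hindered pyridine base at low temperature, which touches no stereocentre.

**Compound list**

1 | 5-hydroxy-2-methoxybenzaldehyde | COc1ccc(O)cc1C=O | starting material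
2 | 3-(hydroxymethyl)-4-methoxyphenol | COc1ccc(O)cc1CO | intermediate
3 | methanol | CO | starting material
4 | 3-(hydroxymethyl)-4,4-dimethoxycyclohexa-2,5-dien-1-one | O=C1C=C(CO)C(OC)(OC)C=C1 | intermediate
5 | trityl hydroperoxide (triphenylmethyl hydroperoxide) | OOC(c1ccccc1)(c1ccccc1)c1ccccc1 | starting material
6 | sodium dienolate of (5R)-3-(hydroxymethyl)-4,4-dimethoxy-5-(trityldioxy)cyclohex-2-en-1-one (peroxide on target carbon C3) | [Na+].[O-]C1=C[C@@H](OOC(c2ccccc2)(c2ccccc2)c2ccccc2)C(OC)(OC)C(CO)=C1 | intermediate
7 | (1S,6R)-4-(hydroxymethyl)-5,5-dimethoxy-7-oxabicyclo[4.1.0]hept-3-en-2-one | O=C1C=C(CO)C(OC)(OC)[C@@H]2O[C@H]12 | intermediate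
8 | tert-butyldimethylsilyl chloride | CC(C)(C)[Si](C)(C)Cl | starting material
9 | (1S,6R)-4-[(tert-butyldimethylsilyloxy)methyl]-5,5-dimethoxy-7-oxabicyclo[4.1.0]hept-3-en-2-one | O=C1C=C(CO[Si](C)(C)C(C)(C)C)C(OC)(OC)[C@@H]2O[C@H]12 | intermediate
10 | (1R,2S,6R)-4-[(tert-butyldimethylsilyloxy)methyl]-5,5-dimethoxy-7-oxabicyclo[4.1.0]hept-3-en-2-ol, hydroxyl trans to the oxirane | O[C@H]1C=C(CO[Si](C)(C)C(C)(C)C)C(OC)(OC)[C@@H]2O[C@H]12 | intermediate
11 | iodomethane | CI | starting material
12 | (1R,2S,6R)-4-[(tert-butyldimethylsilyloxy)methyl]-2,5,5-trimethoxy-7-oxabicyclo[4.1.0]hept-3-ene | CO[C@H]1C=C(CO[Si](C)(C)C(C)(C)C)C(OC)(OC)[C@@H]2O[C@H]12 | intermediate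
13 | water | O | starting material
14 | (1R,5S,6R)-3-[(tert-butyldimethylsilyloxy)methyl]-5-methoxy-7-oxabicyclo[4.1.0]hept-3-en-2-one | CO[C@H]1C=C(CO[Si](C)(C)C(C)(C)C)C(=O)[C@@H]2O[C@H]12 | intermediate
15 | benzoic acid | OC(=O)c1ccccc1 | starting material
16 | (1S,5S,6R)-3-[(tert-butyldimethylsilyloxy)methyl]-6-hydroxy-5-methoxy-2-oxocyclohex-3-en-1-yl benzoate | CO[C@H]1C=C(CO[Si](C)(C)C(C)(C)C)C(=O)[C@@H](OC(=O)c2ccccc2)[C@@H]1O | intermediate
17 | (1R,2S,5S,6R)-3-[(tert-butyldimethylsilyloxy)methyl]-2,6-dihydroxy-5-methoxycyclohex-3-en-1-yl benzoate | CO[C@H]1C=C(CO[Si](C)(C)C(C)(C)C)[C@H](O)[C@@H](OC(=O)c2ccccc2)[C@@H]1O | intermediate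
18 | (1R,2S,5S,6R)-2,6-dihydroxy-3-(hydroxymethyl)-5-methoxycyclohex-3-en-1-yl benzoate | CO[C@H]1C=C(CO)[C@H](O)[C@@H](OC(=O)c2ccccc2)[C@@H]1O | intermediate
19 | benzoyl chloride | O=C(Cl)c1ccccc1 | starting material
20 | [(3S,4R,5R,6S)-5-(benzoyloxy)-4,6-dihydroxy-3-methoxycyclohex-1-en-1-yl]methyl benzoate | CO[C@H]1C=C(COC(=O)c2ccccc2)[C@H](O)[C@@H](OC(=O)c2ccccc2)[C@@H]1O | target

**Summary**

Total step count: 11. Longest linear sequence: 11 steps (1 to 20).

Steps most likely to fail:

1. Step 8. The aldol formed on ring opening may lose the C2 hydroxyl by β-elimination and then methanol, which would aromatise the ring; benzoate may also attack C2 in part. The fallback sets out from 14, avoids any β-hydroxy ketone and comes back at 17. Reduction of 14 with i-Bu2AlH (THF, −78 °C), again directed by the oxirane oxygen, should give the C4 alcohol trans to the oxirane, anti epoxy alcohol F1. In NaOH, t-BuOH/H2O at 40 °C its alkoxide undergoes Payne rearrangement to the C3/C4 vinyl oxirane F2 (not isolated), with inversion at C3 and the C2 hydroxyl set free. Hydroxide then opens F2 at the allylic carbon C4 with inversion to give the all-trans C2,C3,C4-triol F3. The C2 and C4 hydroxyls are cis-1,3 and can be bridged with PhB(OH)2 (toluene, azeotropic drying) to give the 2,4-O-phenylboronate F4, which leaves only the C3 hydroxyl free. BzCl in pyridine converts it to the C3 benzoate boronate F5, and exchange with pinacol releases 17.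

2. Step 3. Enantiofacial discrimination may be insufficient, or the sodium alkoxide of 4 may add to a second dienone and consume the substrate. The fallback sets out from 4, changes the chiral controller and comes back at 9. Compound 4 is silylated first (TBSCl, imidazole) to 3-[(tert-butyldimethylsilyloxy)methyl]-4,4-dimethoxycyclohexa-2,5-dien-1-one F6. F6 is then epoxidised under chiral phase-transfer catalysis (t-BuOOH, NaOH, toluene, 0 °C) with N-benzylcinchonidinium chloride or its pseudo-enantiomer N-benzylcinchoninium chloride, whichever leads to the (1S,6R) oxirane. The ammonium–peroxide ion pair then selects the face, the same C5 substitution directs attack to C3, and the product is 9 directly.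

3. Step 5. Hydride delivery may not be face-selective enough, so that the alcohol cis to the oxirane forms. The fallback sets out from 9, sets C1 by inversion and comes back at 10. Luche reduction (NaBH4, CeCl3·7H2O, MeOH, −78 °C), in which external hydride should attack the face away from the oxirane, gives the syn epoxy alcohol F7. Mitsunobu esterification with 4-nitrobenzoic acid (PPh3, diisopropyl azodicarboxylate, THF, 0 °C) inverts the allylic centre C1 to give the anti 4-nitrobenzoate F8. Methanolysis (K2CO3, MeOH, 0 °C) releases 10.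

Further compounds

F1 | step 8 | C4 alcohol of 14 with the hydroxyl trans to the C2/C3 oxirane (anti epoxy alcohol; C1 methoxy, C6 silyl ether) | CO[C@H]1C=C(CO[Si](C)(C)C(C)(C)C)[C@@H](O)[C@@H]2O[C@H]12
F2 | step 8 | Payne isomer: C3/C4 vinyl oxirane on the face opposite the C2 hydroxyl | CO[C@H]1C=C(CO[Si](C)(C)C(C)(C)C)[C@H]2O[C@H]2[C@@H]1O
F3 | step 8 | all-trans triol: 17 without the benzoyl group | CO[C@H]1C=C(CO[Si](C)(C)C(C)(C)C)[C@H](O)[C@@H](O)[C@@H]1O
F4 | step 8 | 2,4-O-phenylboronate of F3 (boron bridges the C2 and C4 oxygens, C3 hydroxyl free) | CO[C@H]1C=C(CO[Si](C)(C)C(C)(C)C)[C@H](O2)[C@@H](O)[C@@H]1OB2c1ccccc1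
F5 | step 8 | C3 benzoate of boronate F4 | CO[C@H]1C=C(CO[Si](C)(C)C(C)(C)C)[C@H](O2)[C@@H](OC(=O)c3ccccc3)[C@@H]1OB2c1ccccc1
F6 | step 3 | 3-[(tert-butyldimethylsilyloxy)methyl]-4,4-dimethoxycyclohexa-2,5-dien-1-one | O=C1C=C(CO[Si](C)(C)C(C)(C)C)C(OC)(OC)C=C1
F7 | step 5 | C1 epimer of 10 (hydroxyl cis to the oxirane, syn epoxy alcohol) | O[C@@H]1C=C(CO[Si](C)(C)C(C)(C)C)C(OC)(OC)[C@@H]2O[C@H]12
F8 | step 5 | 4-nitrobenzoate of 10 (ester trans to the oxirane) | O=C(O[C@H]1C=C(CO[Si](C)(C)C(C)(C)C)C(OC)(OC)[C@@H]2O[C@H]12)c1ccc(cc1)[N+](=O)[O-]
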